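If the electrophile in this flask were to be used up by the first step within the run, the gas would have to deliver one nucleophile for every electrophile charged.

electrophile 0.039 M; buffer base 0.200 equiv; buffer acid 1.00 equiv; gas 15 mM (held); time 2.5 d

    electrophile + nucleophile → acid + target + leaving group (k1 = 0.73 /M/h)
    protonated nucleophile ⇌ nucleophile + acid, settled at all times (K2 = 4.0 × 10⁻⁶ M)
    buffer acid ⇌ buffer base + acid, settled at all times (K3 = 1.3 × 10⁻¹⁰ M)
    target → over-reaction product (k4 = 0.0015 /h)
    electrophile → decomposition product (k5 = 2.9 × 10⁻⁵ /h)
    gas ⇌ nucleophile, rate k6*(csat - [nucleophile]) (k6 = 0.019 /h, csat = 15 mM)

- part of the electrophile that has reacted at 2.5 d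
- pH of the solution at 2.5 d

I turned that round first. Inflow is largest while the solution holds no nucleophile, and even at that pace it would bring in 43.8% of the electrophile charge over 2.5 d, less than the full charge, so I expected the electrophile in this flask to outlast the run.

Dissolved nucleophile starts at none, so I wrote its balance: inflow, the transfer coefficient times the gap to saturation, against uptake, the first step's rate constant times electrophile times nucleophile. Holding the electrophile at its charge makes uptake pseudo-first-order in nucleophile, at 0.0285 /h beside the transfer coefficient of 0.019 /h. The level then climbs at 0.0475 /h towards the plateau share, the dissolved nucleophile per electrophile charged at which inflow equals uptake: 15.4%. The climb costs a lag of 19.8 h, so uptake at the plateau share over the remaining time gave me 17.6% reacted. I ignored decomposition because its half-life of 1000 d is longer than the run. My reckoning stopped there and gave no pH.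

The forecast said 16.6%, within 15.5% to 17.5%, lower than my figure, and pH 8.36, within 8.2 to 8.5, on the grounds of “gas transfer against consumption”.

The simulation gave 16.6% reacted and pH 8.37.

In this flask the unprotonated nucleophile stood at 15.3% of the electrophile charge at 2.50 d, against my plateau share of 15.4%. I ran the same reckoning on a neighbouring flask with 0.16 M of electrophile, the equivalents and time held. Its plateau share came to 1.31%, and its lag-corrected uptake to 8.06% reacted. That neighbouring flask held unprotonated nucleophile at 1.39% of its electrophile charge and reached 8.11% reacted.

The constants are invented; the flask was simulated.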